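**Compound numbering used throughout:** 1–5 lactate → butenolide; 6–10 arylation; 11–13 methylenation; 14–15 hydrazone; 16–19 key step; 20–24 end game.

## The problem

Compound 24 is (2R,3S,3aR,5S)-3a-allyl-5,7-dimethoxy-2-methyl-3-(3,4,5-trimethoxyphenyl)-3,3a,4,5-tetrahydro-1-benzofuran-6(2H)-one. Its benzofuranone locants (O1, C2, C3, C3a, C4–C7, C7a) are used below for the corresponding atoms of all precursors as well. Ring A (O1–C2–C3–C3a–C7a) is a tetrahydrofuran fused along C3a–C7a to ring B, a cyclohexenone in which O1–C7a=C7–C6=O forms a vinylogous ester with a further methoxy group on C7. Four stereocentres must be set: the C2 methyl and C3 aryl groups are trans, the quaternary C3a carries its allyl group trans to the aryl group, and the C5 methoxy group is cis to the allyl group. C2 can be bought and can steer C3 (addition anti to methyl). The C3 aryl group is next to C3a and can send whichever substituent arrives last at C3a to the face opposite to it. C5 is α to the C6 ketone, is epimerisable, and can only be fixed at the very end. The sensitive groups are the terminal allyl double bond (no hydrogenation, no ozonolysis), the enol-ether half of the vinylogous ester (aqueous acid), the C5 centre (acid or base) and, among the intermediates, an α-methylene lactone whose double bond can move into conjugation with the aryl group. The enabling feature is C3a: it is the α-carbon of the C7a acyl group and bears both the allyl group and the C4H2 link to C5. Once ring B is opened at C7–C7a and O1–C7a is read as a lactone C–O bond, C3a=C4 is the exocyclic methylene of a butyrolactone that can accept C5 as a nucleophile and then allyl as an electrophile.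

## Retrosynthesis

**C5–H (24 ⇒ 22 via 23).** The last operation sets a configuration, not a skeletal bond. Any earlier setting of C5 would be exposed to the base and acid needed to build ring B. 24 is therefore traced to the C5-epimeric mixture 22, both components of which converge on the one lithium dienolate 23. The forward step must protonate C5 of 23 under kinetic control on the face opposite the allyl group.

**O1–C7a and C7–C7a (22 ⇒ 21 ⇒ 20).** Cutting the enol-ether bond O1–C7a gives the hydroxy 2-methoxy-1,3-diketone 21. Cutting C7–C7a of 21 in the Claisen sense gives the δ-keto lactone 20, in which the C2 oxygen is parked on C7a as the lactone oxygen. A cut at C5–C6 or C6–C7 would need an acyl-anion equivalent. The aldol-type pairing of C4–C5 with C7–C7a arrives one oxidation level too high (see Alternative 2). 20 has one ring fewer and no enol ether. The forward reaction needs enolisation of the ketone toward C7 and attack on a hindered lactone carbonyl. The acid closure has only one outlet, because the C2 hydroxyl reaches C6 only through a bridged ring.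

**C6=O from C6=N (20 ⇒ 19).** The ketone is traced to its N,N-dimethylhydrazone 19. This is the form in which the C5–C6–C7 unit can act as a carbon nucleophile without self-condensation. Its removal must spare the lactone and the allyl group.

**C4–C5 and C3a–allyl (19 ⇒ 13 + 15 + 16 via 17 and 18).** Both bonds at the two ends of the C3a=C4 unit are cut together. The aza-enolate 17 of the symmetric hydrazone 15 is the C5 nucleophile, the methylene lactone 13 is the acceptor, and allyl bromide 16 traps the enolate 18. The neighbouring cut, C3a–C4 on an α-allyl lactone enolate, would bring the C4 chain in last and therefore anti to aryl, giving the wrong C3a epimer. Only the order "C4 first, allyl second" places allyl trans to aryl. The precursors are much simpler: 13 has two stereocentres and no quaternary carbon, 15 is achiral and symmetric, 16 is a commodity. The forward reaction must favour 1,4-addition over γ-deprotonation of 13, must keep 18 alive until it is alkylated, and must allylate on the face opposite the aryl group.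

**C3a=C4 (13 ⇒ 12 ⇒ 11 ⇒ 10).** The exocyclic methylene is traced through the ammonium salt 12 to the Mannich base 11 and on to the saturated trans lactone 10. This aminomethylation–elimination sequence installs the one-carbon unit under conditions mild enough to leave the double bond exocyclic.

**C3–aryl (10 ⇒ 5 + 6 via 7, 8, 9).** The aryl group is removed as the cuprate 8, made from bromide 6 through aryllithium 7. This leaves the butenolide 5, whose single stereocentre (C2) directs the addition to the opposite face. The silyl ketene acetal 9 is the immediate adduct. One stereocentre and the whole aryl group are removed in this cut.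

**Butenolide (5 ⇒ 4 ⇒ 3 ⇒ 2 ⇒ 1).** The lactone C–O bond and the C=C bond of 5 are traced through the (Z)-enoate 4 and the aldehyde 3 to the silyl ether 2 of methyl (R)-lactate 1. This puts C2 in the chiral pool. The forward sequence needs a Z-selective olefination and no racemisation of 3.

**Hydrazone (15 ⇒ 14).** A single condensation (step 8) links 15 to 1,3-dimethoxyacetone 14, which already carries both methoxy groups of ring B.

## Roads not taken

**Alternative 1:** Ring A would be cut at O1–C2 and C2–C3 on a still aromatic ring B. Base would unmask the ortho-quinone methide A1. The ammonium ylide from tert-butyl bromoacetate A2 and a cinchona-derived tertiary amine would add to the benzylic carbon (C2–C3). The phenoxide would then displace the ammonium group (O1–C2), a formal [4+1] annulation giving the trans-dihydrobenzofuran ester A3.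
- Merits: one step closes ring A and sets C2 and C3 with reagent-based absolute control. All ring B oxygens come from a simple arene. The intermediates are flat and robust.
- Weak points for 24: the ester must be taken down to a methyl group in about three operations. The quaternary C3a would have to be made by dearomatising para-C-allylation of the C6 phenol after debenzylation, in competition with O-allylation and attack at the methoxy-bearing ortho carbons. Ring B would emerge one oxidation level too high, with a C4=C5 double bond. A conjugate reduction that spares the allyl group and the vinylogous ester would then be needed before C5 could be addressed.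
- Comparison: Alternative 1 is better in convergence and does not depend on a chiral-pool sequence. Against this, the chosen plan makes C3a by an ordinary enolate alkylation whose face is fixed by the adjacent aryl group and delivers ring B at the correct oxidation level. Neither dearomatisation regiochemistry nor a selective reduction arises. The step count of Alternative 1 would be no shorter.

**Alternative 2:** C4–C5 and C7–C7a would be cut in one operation. The lithium enolate of 14 would add to the aldehyde of the quaternary formyl lactone A4 (C4–C5). The second ketone enolate would acylate on the lactone carbonyl (C7–C7a). Acid would re-close O1–C7a and dehydrate to the dienone A5.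
- Merits: ring B is built in one flask from the same three-carbon unit, with no hydrazone. A4 would use the same "allyl second, anti to aryl" logic.
- Weak points for 24: A4 is a non-enolisable β-formyl lactone, the kind of compound that nucleophilic bases cleave by retro-Claisen deformylation. C4 could therefore be lost under the aldol conditions themselves. Preparing A4 requires C-allylation of an α-formyl lactone enolate against O-allylation. A5 is one oxidation level above 24, so a 1,4-reduction of C4=C5 that spares the terminal alkene and the vinylogous ester must follow.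
- Comparison: the ring construction is shorter (one step against three), and a conjugate reduction would generate the C5 enolate directly, so reduction and C5 protonation could be merged. Against this, the chosen plan brings C4 in as a robust exocyclic methylene (Michael instead of aldol), reaches the correct oxidation level without a chemoselective reduction, and avoids the deformylation risk.

**Alternative 3:** This road changes only the access to 13. Ring A would be cut at C2–C3 and at the lactone bond O1–C7a. An allylchromium species (divalent chromium) from the bromomethyl cinnamate A6 would add through its aryl-bearing carbon to acetaldehyde A7 (C2–C3, anti). The alkoxide would lactonise onto the ester (O1–C7a) to give the trans methylene lactone A8, which has the structure of 13.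
- Merits: two or three steps from a benzaldehyde instead of seven. No organocopper step and no separate methylenation. The exocyclic double bond is formed without base, so it cannot migrate.
- Weak points for 24: there is no absolute control. A8 would be racemic unless an enantioselective carbonyl allylation could be made to work on this 2-alkoxycarbonylallyl system, which is not established. The anti preference depends on the metal (zinc and indium tend toward the cis lactone). A7 is volatile and prone to self-condensation.
- Comparison: Alternative 3 is clearly better in step economy. The chosen plan sets against it a secured absolute configuration from 1 and a dependable trans arylation. If a resolution or an asymmetric variant became available, A8 could replace steps 1–7 without changing the key step.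

Key step: step 9

**Assumptions.** 14 is taken to be purchasable. Where both C5 epimers are carried (19, 20, 21, 22), the SMILES leaves that carbon without a stereodescriptor.

## Route

Step 1
Reactants: 1 methyl (R)-lactate
Product: 2 methyl (R)-2-[(tert-butyldimethylsilyl)oxy]propanoate
Conditions: TBSCl, imidazole, DMF, 0 °C → rt
Reagents that add atoms: tert-butyldimethylsilyl chloride, CC(C)(C)[Si](C)(C)Cl
Why: Imidazole-promoted silylation of a secondary alcohol; the stereocentre is not involved, and the silyl ether survives hydride reduction and the olefination base but leaves under the acid of step 4.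

Step 2
Reactants: 2 methyl (R)-2-[(tert-butyldimethylsilyl)oxy]propanoate
Product: 3 (R)-2-[(tert-butyldimethylsilyl)oxy]propanal
Conditions: iBu2AlH, CH2Cl2, −78 °C; aq. potassium sodium tartrate
Reagents that add atoms: none
Why: Partial reduction of an ester with iBu2AlH stops at the aluminium hemiacetal at −78 °C; the α-silyloxy aldehyde should keep its configuration if used crude and without chromatography.

Step 3
Reactants: 3 (R)-2-[(tert-butyldimethylsilyl)oxy]propanal
Product: 4 methyl (R,Z)-4-[(tert-butyldimethylsilyl)oxy]pent-2-enoate
Conditions: (CF3CH2O)2P(O)CH2CO2Me, KN(SiMe3)2, 18-crown-6, THF, −78 °C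
Reagents that add atoms: methyl 2-[bis(2,2,2-trifluoroethoxy)phosphoryl]acetate, COC(=O)CP(=O)(OCC(F)(F)F)OCC(F)(F)F
Why: Still–Gennari variant of the Horner–Wadsworth–Emmons olefination; the electron-poor phosphonate under dissociating conditions eliminates rapidly from the kinetic adduct and should give the (Z)-enoate needed for ring closure.

Step 4
Reactants: 4 methyl (R,Z)-4-[(tert-butyldimethylsilyl)oxy]pent-2-enoate
Product: 5 (R)-5-methylfuran-2(5H)-one
Conditions: TsOH·H2O (cat.), MeOH, rt
Reagents that add atoms: none
Why: Acid-catalysed desilylation frees the γ-hydroxy (Z)-enoate, which lactonises spontaneously (intramolecular transesterification); any (E)-isomer cannot cyclise and is removed, and acid is used because base would isomerise the butenolide through its dienolate.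

Step 5
Reactants: 6 5-bromo-1,2,3-trimethoxybenzene; 5 (R)-5-methylfuran-2(5H)-one
Product: 10 (4R,5R)-5-methyl-4-(3,4,5-trimethoxyphenyl)dihydrofuran-2(3H)-one (trans), via aryllithium 7 (not isolated), via lithium diarylcuprate 8 (not isolated), via silyl ketene acetal 9 (not isolated)
Conditions: 6, n-BuLi, THF, −78 °C; CuI (0.5 equiv per aryllithium), −40 °C; 5, Me3SiCl, −78 °C; aq. NH4Cl
Reagents that add atoms: none
Why: Bromine–lithium exchange, formation of the Gilman cuprate (monovalent copper) and Me3SiCl-accelerated conjugate addition to the butenolide; the cuprate should approach the face anti to the γ-methyl group, setting C3 of 24 trans to C2.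

Step 6
Reactants: 10 (4R,5R)-5-methyl-4-(3,4,5-trimethoxyphenyl)dihydrofuran-2(3H)-one
Product: 11 (3R,4R,5R)-3-[(dimethylamino)methyl]-5-methyl-4-(3,4,5-trimethoxyphenyl)dihydrofuran-2(3H)-one
Conditions: LiN(iPr)2, THF, −78 °C; CH2=NMe2+ I−, −78 °C → rt
Reagents that add atoms: dimethylmethyleneiminium iodide, C=[N+](C)C.[I-]
Why: Mannich reaction of the lithium lactone enolate with the preformed iminium salt; the reagent should enter anti to the aryl group, but this centre becomes sp2 again in step 7.

Step 7
Reactants: 11 (3R,4R,5R)-3-[(dimethylamino)methyl]-5-methyl-4-(3,4,5-trimethoxyphenyl)dihydrofuran-2(3H)-one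
Product: 13 (4S,5R)-5-methyl-3-methylidene-4-(3,4,5-trimethoxyphenyl)dihydrofuran-2(3H)-one (trans), via ammonium iodide 12 (not isolated)
Conditions: MeI, MeOH, rt; then aq. NaHCO3, CH2Cl2, rt
Reagents that add atoms: none
Why: Exhaustive N-methylation followed by E1cB elimination of trimethylamine (α-methylenation of a lactone through its Mannich base); hydrogen carbonate is basic enough for the elimination but should be too weak to move the double bond into the ring.

Step 8
Reactants: 14 1,3-dimethoxyacetone
Product: 15 2-(1,3-dimethoxypropan-2-ylidene)-1,1-dimethylhydrazine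
Conditions: Me2NNH2, AcOH (cat.), EtOH, reflux
Reagents that add atoms: 1,1-dimethylhydrazine, CN(C)N
Why: Acid-catalysed condensation of a ketone with an unsymmetrical hydrazine; the ketone is symmetric, so a single hydrazone without geometric isomers should form.

Step 9
Reactants: 15 2-(1,3-dimethoxypropan-2-ylidene)-1,1-dimethylhydrazine; 13 (4S,5R)-5-methyl-3-methylidene-4-(3,4,5-trimethoxyphenyl)dihydrofuran-2(3H)-one; 16 allyl bromide
Product: 19 (3R,4S,5R)-3-[3-(2,2-dimethylhydrazinylidene)-2,4-dimethoxybutyl]-5-methyl-3-(prop-2-en-1-yl)-4-(3,4,5-trimethoxyphenyl)dihydrofuran-2(3H)-one (both epimers at the side-chain methoxy carbon), via lithium aza-enolate 17 (not isolated), via lithium lactone enolate 18 (not isolated)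
Conditions: 15, LiN(iPr)2, THF, −78 °C; 13 added slowly, −78 °C; then 16, DMPU, −78 → −30 °C
Reagents that add atoms: none
Why: LiN(iPr)2 removes a proton from one methoxymethyl carbon of 15, and the carbon terminus of aza-enolate 17 adds to the exocyclic methylene of 13 (C4–C5) to give the tetrasubstituted lactone enolate 18, which allyl bromide then alkylates at C3a. The closest known reaction type is the Michael addition of lithiated ketone hydrazones to α,β-unsaturated esters and lactones with in situ α-alkylation of the resulting ester enolate (three-component conjugate addition–alkylation). Enolate 18 should persist because the hydrazone α-protons are no more acidic than a lactone α-proton and proton transfer is slow at −78 °C. No ring is closed. The new quaternary centre C3a is controlled by the adjacent C3 aryl group: the electrophile should approach the planar enolate on the face opposite the aryl group, so the allyl group ends trans to aryl and the C4 chain cis to it, as in 24, which is why C4 must be in place before the allyl group arrives. The side-chain methoxy carbon (C5) is formed without control and is carried as a mixture because step 12 resets it. The step needs 1,4-addition to win over 1,2-addition and over removal of the benzylic γ-proton of 13; the unhindered, highly electrophilic exocyclic methylene, the soft aza-enolate, the low temperature and the slow addition of 13 to an excess of nucleophile (which also suppresses oligomerisation) should secure this.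

Step 10
Reactants: 19 (3R,4S,5R)-3-[3-(2,2-dimethylhydrazinylidene)-2,4-dimethoxybutyl]-5-methyl-3-(prop-2-en-1-yl)-4-(3,4,5-trimethoxyphenyl)dihydrofuran-2(3H)-one (both epimers)
Product: 20 (3R,4S,5R)-3-(2,4-dimethoxy-3-oxobutyl)-5-methyl-3-(prop-2-en-1-yl)-4-(3,4,5-trimethoxyphenyl)dihydrofuran-2(3H)-one (both epimers at the side-chain methoxy carbon)
Conditions: CuCl2, THF/aq. phosphate buffer (pH 7), rt
Reagents that add atoms: water, O
Why: Hydrolysis of an N,N-dimethylhydrazone promoted by divalent copper, which binds the dimethylamino nitrogen and activates C=N toward water at neutral pH; the lactone and the terminal alkene should be untouched, and epimerisation at the methoxy carbon is of no consequence.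

Step 11
Reactants: 20 (3R,4S,5R)-3-(2,4-dimethoxy-3-oxobutyl)-5-methyl-3-(prop-2-en-1-yl)-4-(3,4,5-trimethoxyphenyl)dihydrofuran-2(3H)-one (both epimers)
Product: 22 (2R,3S,3aR)-5,7-dimethoxy-2-methyl-3a-(prop-2-en-1-yl)-3-(3,4,5-trimethoxyphenyl)-3,3a,4,5-tetrahydro-1-benzofuran-6(2H)-one (mixture of C5 epimers), via hydroxy diketone 21 (not isolated)
Conditions: KN(SiMe3)2 (2.2 equiv), THF, −78 → 0 °C; aq. HCl work-up; then TsOH·H2O (cat.), toluene, 4 Å MS, 60 °C
Reagents that add atoms: none
Why: Intramolecular Claisen (Dieckmann-type) condensation of a δ-keto lactone: the kinetic potassium enolate at the methoxymethyl carbon C7 attacks the lactone carbonyl (six-membered, enolendo-exo-trig), the C2 alkoxide is expelled and the second equivalent of base drives the reaction by deprotonating the 1,3-diketone, whereas an enolate on the C5 side could only close a four-membered ring and reverts. Acid then closes O1–C7a by hemiketalisation and dehydration to the vinylogous ester; C5 equilibrates under these conditions and is set in step 12.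

Step 12
Reactants: 22 (2R,3S,3aR)-5,7-dimethoxy-2-methyl-3a-(prop-2-en-1-yl)-3-(3,4,5-trimethoxyphenyl)-3,3a,4,5-tetrahydro-1-benzofuran-6(2H)-one (mixture of C5 epimers)
Product: 24 (2R,3S,3aR,5S)-5,7-dimethoxy-2-methyl-3a-(prop-2-en-1-yl)-3-(3,4,5-trimethoxyphenyl)-3,3a,4,5-tetrahydro-1-benzofuran-6(2H)-one, via lithium dienolate 23 (not isolated)
Conditions: LiN(iPr)2, THF, −78 °C; then cannulated into AcOH/THF, −78 °C
Reagents that add atoms: none
Why: α′-Deprotonation of the vinylogous ester at C5 gives the cross-conjugated dienolate common to both epimers; diastereoselective kinetic protonation should occur on the face opposite the pseudo-axial C3a allyl group (1,3-relationship to C5), leaving H trans and methoxy cis to allyl, and the inverse quench into excess acid prevents enolate–ketone equilibration.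

## Compound list

1 | methyl (R)-lactate | C[C@@H](O)C(=O)OC | starting material
2 | methyl (R)-2-[(tert-butyldimethylsilyl)oxy]propanoate | C[C@@H](O[Si](C)(C)C(C)(C)C)C(=O)OC | intermediate
3 | (R)-2-[(tert-butyldimethylsilyl)oxy]propanal | C[C@@H](O[Si](C)(C)C(C)(C)C)C=O | intermediate
4 | methyl (R,Z)-4-[(tert-butyldimethylsilyl)oxy]pent-2-enoate | C[C@@H](O[Si](C)(C)C(C)(C)C)/C=C\C(=O)OC | intermediate
5 | (R)-5-methylfuran-2(5H)-one | C[C@H]1OC(=O)C=C1 | intermediate
6 | 5-bromo-1,2,3-trimethoxybenzene | COc1cc(Br)cc(OC)c1OC | starting material
7 | (3,4,5-trimethoxyphenyl)lithium | [Li]c1cc(OC)c(OC)c(OC)c1 | intermediate (not isolated)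
8 | lithium bis(3,4,5-trimethoxyphenyl)cuprate | [Li+].COc1cc([Cu-]c2cc(OC)c(OC)c(OC)c2)cc(OC)c1OC | intermediate (not isolated)
9 | trimethyl{[(4R,5R)-5-methyl-4-(3,4,5-trimethoxyphenyl)-4,5-dihydrofuran-2-yl]oxy}silane | C[C@H]1OC(O[Si](C)(C)C)=C[C@@H]1c1cc(OC)c(OC)c(OC)c1 | intermediate (not isolated)
10 | (4R,5R)-5-methyl-4-(3,4,5-trimethoxyphenyl)dihydrofuran-2(3H)-one (trans) | C[C@H]1OC(=O)C[C@@H]1c1cc(OC)c(OC)c(OC)c1 | intermediate
11 | (3R,4R,5R)-3-[(dimethylamino)methyl]-5-methyl-4-(3,4,5-trimethoxyphenyl)dihydrofuran-2(3H)-one | CN(C)C[C@@H]1C(=O)O[C@H](C)[C@H]1c1cc(OC)c(OC)c(OC)c1 | intermediate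
12 | N,N,N-trimethyl-1-[(3R,4R,5R)-5-methyl-2-oxo-4-(3,4,5-trimethoxyphenyl)oxolan-3-yl]methanaminium iodide | C[N+](C)(C)C[C@@H]1C(=O)O[C@H](C)[C@H]1c1cc(OC)c(OC)c(OC)c1.[I-] | intermediate (not isolated)
13 | (4S,5R)-5-methyl-3-methylidene-4-(3,4,5-trimethoxyphenyl)dihydrofuran-2(3H)-one (trans) | C=C1C(=O)O[C@H](C)[C@H]1c1cc(OC)c(OC)c(OC)c1 | intermediate
14 | 1,3-dimethoxyacetone | COCC(=O)COC | starting material
15 | 2-(1,3-dimethoxypropan-2-ylidene)-1,1-dimethylhydrazine | COCC(COC)=NN(C)C | intermediate
16 | allyl bromide | C=CCBr | starting material
17 | lithium 1-(1,3-dimethoxyprop-1-en-2-yl)-2,2-dimethylhydrazin-1-ide (aza-enolate of 15) | COCC(=COC)N([Li])N(C)C | intermediate (not isolated)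
18 | lithium (4S,5R)-3-[3-(2,2-dimethylhydrazinylidene)-2,4-dimethoxybutyl]-5-methyl-4-(3,4,5-trimethoxyphenyl)-4,5-dihydrofuran-2-olate | COCC(=NN(C)C)C(OC)CC1=C(O[Li])O[C@H](C)[C@H]1c1cc(OC)c(OC)c(OC)c1 | intermediate (not isolated)
19 | (3R,4S,5R)-3-[3-(2,2-dimethylhydrazinylidene)-2,4-dimethoxybutyl]-5-methyl-3-(prop-2-en-1-yl)-4-(3,4,5-trimethoxyphenyl)dihydrofuran-2(3H)-one, both epimers at the side-chain methoxy carbon | C=CC[C@]1(CC(OC)C(=NN(C)C)COC)C(=O)O[C@H](C)[C@H]1c1cc(OC)c(OC)c(OC)c1 | intermediate
20 | (3R,4S,5R)-3-(2,4-dimethoxy-3-oxobutyl)-5-methyl-3-(prop-2-en-1-yl)-4-(3,4,5-trimethoxyphenyl)dihydrofuran-2(3H)-one, both epimers at the side-chain methoxy carbon | C=CC[C@]1(CC(OC)C(=O)COC)C(=O)O[C@H](C)[C@H]1c1cc(OC)c(OC)c(OC)c1 | intermediate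
21 | (4R)-4-[(1S,2R)-2-hydroxy-1-(3,4,5-trimethoxyphenyl)propyl]-2,6-dimethoxy-4-(prop-2-en-1-yl)cyclohexane-1,3-dione, epimers at C2 and C6 in equilibrium with the enols | C=CC[C@@]1(CC(OC)C(=O)C(OC)C1=O)[C@H](c1cc(OC)c(OC)c(OC)c1)[C@@H](C)O | intermediate (not isolated)
22 | (2R,3S,3aR)-5,7-dimethoxy-2-methyl-3a-(prop-2-en-1-yl)-3-(3,4,5-trimethoxyphenyl)-3,3a,4,5-tetrahydro-1-benzofuran-6(2H)-one, mixture of C5 epimers | C=CC[C@]12CC(OC)C(=O)C(OC)=C1O[C@H](C)[C@H]2c1cc(OC)c(OC)c(OC)c1 | intermediate
23 | lithium (2R,3S,3aR)-5,7-dimethoxy-2-methyl-3a-(prop-2-en-1-yl)-3-(3,4,5-trimethoxyphenyl)-2,3,3a,4-tetrahydro-1-benzofuran-6-olate | C=CC[C@]12CC(OC)=C(O[Li])C(OC)=C1O[C@H](C)[C@H]2c1cc(OC)c(OC)c(OC)c1 | intermediate (not isolated)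
24 | (2R,3S,3aR,5S)-5,7-dimethoxy-2-methyl-3a-(prop-2-en-1-yl)-3-(3,4,5-trimethoxyphenyl)-3,3a,4,5-tetrahydro-1-benzofuran-6(2H)-one | C=CC[C@]12C[C@H](OC)C(=O)C(OC)=C1O[C@H](C)[C@H]2c1cc(OC)c(OC)c(OC)c1 | target

## Step count and risks

Total: 12 steps. Longest linear sequence: 11 steps (steps 1–7, then 9–12). Step 8 is a one-step side branch.

**Step 9 (key step).** Three things may go wrong.
- The strongly basic aza-enolate may remove the benzylic γ-proton of 13 instead of adding, which moves the double bond into the ring. 1,2-Addition or anionic oligomerisation of the acceptor may also intervene.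
- After the addition, a proton may pass from the remaining methoxymethyl group of the hydrazone to the lactone enolate through a six-membered transition state. The allyl group would then end up on the hydrazone side.
- Facial selectivity of the allylation may be eroded, because the C2 methyl group lies on the face the electrophile has to use.

Fallback, setting out from 13 and 14 and coming back at 19: the two C–C bonds are made separately, and the first one without strong base. 14 is condensed with pyrrolidine to the enamine 1-(1,3-dimethoxyprop-1-en-2-yl)pyrrolidine F1. Stork enamine addition of F1 to 13 and mild aqueous acid give the keto lactone (3S,4R,5R)-3-(2,4-dimethoxy-3-oxobutyl)-5-methyl-4-(3,4,5-trimethoxyphenyl)dihydrofuran-2(3H)-one F2. The ketone is masked again with 1,1-dimethylhydrazine as (3S,4R,5R)-3-[3-(2,2-dimethylhydrazinylidene)-2,4-dimethoxybutyl]-5-methyl-4-(3,4,5-trimethoxyphenyl)dihydrofuran-2(3H)-one F3. One equivalent of LiN(iPr)2 at −78 °C should remove the lactone α-proton faster than a hydrazone α-proton, and allylation with 16 anti to aryl gives 19.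

**Step 11.** Attack on a lactone carbonyl flanked by the quaternary C3a may be slow. The ketone enolate may then be diverted into intermolecular condensation or unproductive enolisation toward C5. The acid closure may also stop short of full dehydration.

Fallback, setting out from 19 and coming back at 21: the ring is closed before the hydrazone is removed. LiN(iPr)2 (two equivalents) metalates 19 at the less substituted α-carbon C7, and the more nucleophilic aza-enolate acylates on the lactone carbonyl. This gives (6R)-3-(2,2-dimethylhydrazinylidene)-6-[(1S,2R)-2-hydroxy-1-(3,4,5-trimethoxyphenyl)propyl]-2,4-dimethoxy-6-(prop-2-en-1-yl)cyclohexan-1-one F4. Aqueous acid hydrolyses the hydrazone to 21, which closes to 22 under the acid conditions of step 11.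

**Step 12.** The facial preference of the protonation may be poor, because the aryl group on C3 also reaches toward the upper face of ring B. Equilibration during the quench may return the more stable epimer.

Fallback, setting out from 22 and coming back at 24: the stereoselective protonation is replaced by separation and recycling. The two diastereomers of 22 are separated by chromatography into 24 and (2R,3S,3aR,5R)-5,7-dimethoxy-2-methyl-3a-(prop-2-en-1-yl)-3-(3,4,5-trimethoxyphenyl)-3,3a,4,5-tetrahydro-1-benzofuran-6(2H)-one F5. F5 is re-equilibrated with NaOMe in MeOH and separated again until the material has been funnelled into 24.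

**Step 5.** The electron-rich aryl group may transfer sluggishly from the Gilman reagent, half of it is lost by design, and the small methyl group may give incomplete facial control. Warming to compensate risks base-induced isomerisation of 5.

Fallback, setting out from 5 and coming back at 10: rhodium-catalysed conjugate addition of 3,4,5-trimethoxyphenylboronic acid (Hayashi–Miyaura reaction) with [Rh(cod)OH]2 in dioxane/H2O at 50 °C without added base, again anti to the methyl group. No new intermediate is formed.

**Step 7.** Under base the exocyclic double bond may migrate into conjugation with the aryl group, giving the endocyclic butenolide, an isomer useless for step 9.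

Fallback, setting out from 10 and coming back at 13: the methylene group is introduced under buffered acidic conditions. Carboxylation of 10 with methyl magnesium carbonate (MeOMgOCO2Me, DMF, 130 °C) and acidification give (3R,4R,5R)-5-methyl-2-oxo-4-(3,4,5-trimethoxyphenyl)oxolane-3-carboxylic acid F6. Decarboxylative Mannich methylenation of F6 with aqueous formaldehyde and Et2NH in NaOAc/AcOH gives 13.

## Further compounds

F1 | step 9 | 1-(1,3-dimethoxyprop-1-en-2-yl)pyrrolidine | COCC(=COC)N1CCCC1
F2 | step 9 | (3S,4R,5R)-3-(2,4-dimethoxy-3-oxobutyl)-5-methyl-4-(3,4,5-trimethoxyphenyl)dihydrofuran-2(3H)-one | COCC(=O)C(OC)C[C@@H]1C(=O)O[C@H](C)[C@H]1c1cc(OC)c(OC)c(OC)c1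
F3 | step 9 | (3S,4R,5R)-3-[3-(2,2-dimethylhydrazinylidene)-2,4-dimethoxybutyl]-5-methyl-4-(3,4,5-trimethoxyphenyl)dihydrofuran-2(3H)-one | COCC(=NN(C)C)C(OC)C[C@@H]1C(=O)O[C@H](C)[C@H]1c1cc(OC)c(OC)c(OC)c1
F4 | step 11 | (6R)-3-(2,2-dimethylhydrazinylidene)-6-[(1S,2R)-2-hydroxy-1-(3,4,5-trimethoxyphenyl)propyl]-2,4-dimethoxy-6-(prop-2-en-1-yl)cyclohexan-1-one | C=CC[C@@]1(CC(OC)C(=NN(C)C)C(OC)C1=O)[C@H](c1cc(OC)c(OC)c(OC)c1)[C@@H](C)O
F5 | step 12 | (2R,3S,3aR,5R)-5,7-dimethoxy-2-methyl-3a-(prop-2-en-1-yl)-3-(3,4,5-trimethoxyphenyl)-3,3a,4,5-tetrahydro-1-benzofuran-6(2H)-one | C=CC[C@]12C[C@@H](OC)C(=O)C(OC)=C1O[C@H](C)[C@H]2c1cc(OC)c(OC)c(OC)c1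
F0 | step 5 | none | none
F6 | step 7 | (3R,4R,5R)-5-methyl-2-oxo-4-(3,4,5-trimethoxyphenyl)oxolane-3-carboxylic acid | OC(=O)[C@@H]1C(=O)O[C@H](C)[C@H]1c1cc(OC)c(OC)c(OC)c1
A1 | alternative 1 | 3-(benzyloxy)-2,4-dimethoxy-6-[(3,4,5-trimethoxyphenyl)methylidene]cyclohexa-2,4-dien-1-one | O=C1C(OC)=C(OCc2ccccc2)C(OC)=CC1=Cc3cc(OC)c(OC)c(OC)c3
A2 | alternative 1 | tert-butyl bromoacetate | CC(C)(C)OC(=O)CBr
A3 | alternative 1 | tert-butyl (2S,3S)-6-(benzyloxy)-5,7-dimethoxy-3-(3,4,5-trimethoxyphenyl)-2,3-dihydro-1-benzofuran-2-carboxylate (trans) | c12cc(OC)c(OCc3ccccc3)c(OC)c1O[C@H](C(=O)OC(C)(C)C)[C@H]2c1cc(OC)c(OC)c(OC)c1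
A4 | alternative 2 | (3S,4S,5R)-5-methyl-2-oxo-3-(prop-2-en-1-yl)-4-(3,4,5-trimethoxyphenyl)oxolane-3-carbaldehyde | C=CC[C@]1(C=O)C(=O)O[C@H](C)[C@H]1c1cc(OC)c(OC)c(OC)c1
A5 | alternative 2 | (2R,3S,3aS)-5,7-dimethoxy-2-methyl-3a-(prop-2-en-1-yl)-3-(3,4,5-trimethoxyphenyl)-3,3a-dihydro-1-benzofuran-6(2H)-one | C=CC[C@]12C=C(OC)C(=O)C(OC)=C1O[C@H](C)[C@H]2c1cc(OC)c(OC)c(OC)c1
A6 | alternative 3 | methyl (Z)-2-(bromomethyl)-3-(3,4,5-trimethoxyphenyl)prop-2-enoate | COC(=O)/C(CBr)=C/c1cc(OC)c(OC)c(OC)c1
A7 | alternative 3 | acetaldehyde | CC=O
A8 | alternative 3 | trans-5-methyl-3-methylidene-4-(3,4,5-trimethoxyphenyl)dihydrofuran-2(3H)-one (same structure as 13) | C=C1C(=O)O[C@H](C)[C@H]1c1cc(OC)c(OC)c(OC)c1
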